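**Assumptions.** The target has no stereocentre (C2 carries two identical methyl groups), so "single enantiomer" means the one achiral compound and nothing stereochemical has to be set. Metal salts that are simply protonated at work-up (enolates, alkoxides, carboxylates) are not numbered separately. Indane locants used throughout: C2 = CMe2; C4 = aromatic carbon next to the ring fusion (ends as CH2OAc); C5 = central carbon (OH → vinyl → CH2CH2Cl); C6 = carbon next to the aromatic CH (ends as CH2O-butanoyl); C7 = aromatic CH.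

**Retrosynthetic overview**
- Target ⇒ 5-vinyl-indane-4,6-diester: vinyl → CH2CH2Cl by hydroboration then chlorination; the two ester carbons are told apart sterically (C6 ester saponified first, C4 ester reduced later).
- Vinyl diester ⇒ aryl triflate ⇒ dimethyl 5-hydroxy-2,2-dimethylindane-4,6-dicarboxylate (Stille coupling).
- Key disconnection: the phenol ring ⇒ 2-(hydroxymethylidene)-4,4-dimethylcyclopentanone + dimethyl 3-oxopentanedioate (intermolecular Knoevenagel/aldol condensation, then ring-closing aldol and aromatisation).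
- Hydroxymethylidene ketone ⇒ 3,3-dimethylcyclopentanone + ethyl formate (crossed Claisen); the ketone ⇒ 3-methylcyclopent-2-enone + methyl (conjugate addition).
- Ring order: the cyclopentane is bought; the benzene ring is built onto it second; no further rings.

**Step 1**
Reactants: 1 3-methylcyclopent-2-en-1-one
Product: 2 3,3-dimethylcyclopentan-1-one
Conditions: MeMgBr (1.3 equiv), CuBr·SMe2 (5 mol %), THF, −30 → 0 °C; then 1 M HCl
Reagents that add atoms: methylmagnesium bromide C[Mg]Br
Why: Copper-catalysed conjugate (Michael-type) addition of the methyl Grignard to the β-methyl enone builds the quaternary CMe2 carbon; the product is achiral.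

**Step 2**
Reactants: 2 3,3-dimethylcyclopentan-1-one; 3 ethyl formate
Product: 4 (2Z)-2-(hydroxymethylidene)-4,4-dimethylcyclopentan-1-one
Conditions: NaH (1.5 equiv), EtOH (cat.), THF, 0 °C → rt; then cold 1 M HCl
Reagents that add atoms: none
Why: Crossed Claisen condensation with non-enolisable ethyl formate; under equilibrating conditions the formyl group settles on the unhindered α-CH2 rather than the neopentyl α-CH2 beside CMe2, and the product is held as its stable sodium enolate.

**Step 3**
Reactants: 4 (2Z)-2-(hydroxymethylidene)-4,4-dimethylcyclopentan-1-one; 5 dimethyl 3-oxopentanedioate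
Product: 7 dimethyl 5-hydroxy-2,2-dimethyl-2,3-dihydro-1H-indene-4,6-dicarboxylate, via Knoevenagel adduct 6 (not isolated)
Conditions: NaOMe (2.2 equiv), MeOH, 0 °C → rt, 48 h, then reflux 2 h; aq. HCl
Reagents that add atoms: none
Why: Key step: intermolecular Knoevenagel-type aldol condensation of one active CH2 of 5 with the formyl carbon of 4 joins the fragments, then intramolecular aldol of the second CH2 onto the ring ketone, two dehydrations and enolisation give the 2-hydroxyisophthalate (Prelog-type [3+3] benzannulation); 5 is symmetric, so only one substitution pattern can form.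

**Step 4**
Reactants: 7 dimethyl 5-hydroxy-2,2-dimethyl-2,3-dihydro-1H-indene-4,6-dicarboxylate
Product: 8 dimethyl 2,2-dimethyl-5-[(trifluoromethanesulfonyl)oxy]-2,3-dihydro-1H-indene-4,6-dicarboxylate
Conditions: Tf2O (1.3 equiv), pyridine (3 equiv), CH2Cl2, 0 °C → rt
Reagents that add atoms: trifluoromethanesulfonic anhydride O=S(=O)(OS(=O)(=O)C(F)(F)F)C(F)(F)F
Why: O-Sulfonylation of the acidic, ester-flanked phenol turns the C5 oxygen into a cross-coupling handle; the esters are inert.

**Step 5**
Reactants: 8 dimethyl 2,2-dimethyl-5-[(trifluoromethanesulfonyl)oxy]-2,3-dihydro-1H-indene-4,6-dicarboxylate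
Product: 9 dimethyl 5-ethenyl-2,2-dimethyl-2,3-dihydro-1H-indene-4,6-dicarboxylate
Conditions: Bu3SnCH=CH2 (1.3 equiv), Pd(PPh3)4 (5 mol %), LiCl (3 equiv), 1,4-dioxane, 100 °C
Reagents that add atoms: tributyl(vinyl)stannane C=C[Sn](CCCC)(CCCC)CCCC
Why: LiCl-promoted Stille coupling of an electron-poor aryl triflate with the small vinyl group tolerates both ortho esters and installs the two-carbon chain at C5.

**Step 6**
Reactants: 9 dimethyl 5-ethenyl-2,2-dimethyl-2,3-dihydro-1H-indene-4,6-dicarboxylate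
Product: 10 5-ethenyl-4-(methoxycarbonyl)-2,2-dimethyl-2,3-dihydro-1H-indene-6-carboxylic acid
Conditions: LiOH·H2O (1.15 equiv), THF/MeOH/H2O 3:1:1, rt, followed by TLC; then 1 M HCl
Reagents that add atoms: lithium hydroxide [Li+].[OH-]
Why: Sterically controlled BAc2 saponification: the C6 ester has one ortho substituent, whereas the C4 ester is flanked on both sides (vinyl and ring CH2) like a 2,6-dialkylbenzoate and survives one equivalent of hydroxide.

**Step 7**
Reactants: 10 5-ethenyl-4-(methoxycarbonyl)-2,2-dimethyl-2,3-dihydro-1H-indene-6-carboxylic acid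
Product: 12 methyl 5-ethenyl-6-(hydroxymethyl)-2,2-dimethyl-2,3-dihydro-1H-indene-4-carboxylate, via mixed carbonic anhydride 11 (not isolated)
Conditions: i-BuOCOCl (1.1 equiv), N-methylmorpholine (1.1 equiv), THF, −15 °C, 30 min; then NaBH4 (3 equiv), H2O, 0 °C
Reagents that add atoms: isobutyl chloroformate CC(C)COC(=O)Cl (its atoms are in 11 only)
Why: Mixed-anhydride activation and borohydride reduction convert only the free acid to CH2OH; NaBH4 neither reduces the hindered methyl benzoate nor hydroborates the styrene, as BH3 would.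

**Step 8**
Reactants: 12 methyl 5-ethenyl-6-(hydroxymethyl)-2,2-dimethyl-2,3-dihydro-1H-indene-4-carboxylate
Product: 13 methyl 6-{[(tert-butyldimethylsilyl)oxy]methyl}-5-ethenyl-2,2-dimethyl-2,3-dihydro-1H-indene-4-carboxylate
Conditions: TBSCl (1.3 equiv), imidazole (2.5 equiv), DMF, rt
Reagents that add atoms: tert-butyldimethylsilyl chloride CC(C)(C)[Si](C)(C)Cl
Why: Standard silylation masks the C6 CH2OH so the two benzylic oxygens remain distinguishable.

**Step 9**
Reactants: 13 methyl 6-{[(tert-butyldimethylsilyl)oxy]methyl}-5-ethenyl-2,2-dimethyl-2,3-dihydro-1H-indene-4-carboxylate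
Product: 14 (6-{[(tert-butyldimethylsilyl)oxy]methyl}-5-ethenyl-2,2-dimethyl-2,3-dihydro-1H-inden-4-yl)methanol
Conditions: LiAlH4 (1.5 equiv), THF, 0 °C → rt; Fieser work-up
Reagents that add atoms: none
Why: Hydride reduction with LiAlH4 takes even a di-ortho-substituted benzoate to the benzylic alcohol, while the silyl ether and the styrene are untouched.

**Step 10**
Reactants: 14 (6-{[(tert-butyldimethylsilyl)oxy]methyl}-5-ethenyl-2,2-dimethyl-2,3-dihydro-1H-inden-4-yl)methanol
Product: 15 (6-{[(tert-butyldimethylsilyl)oxy]methyl}-5-ethenyl-2,2-dimethyl-2,3-dihydro-1H-inden-4-yl)methyl acetate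
Conditions: Ac2O (1.5 equiv), pyridine, DMAP (5 mol %), CH2Cl2, 0 °C → rt
Reagents that add atoms: acetic anhydride CC(=O)OC(C)=O
Why: DMAP-catalysed acylation of the only free hydroxyl places the acetate on the C4 CH2O.

**Step 11**
Reactants: 15 (6-{[(tert-butyldimethylsilyl)oxy]methyl}-5-ethenyl-2,2-dimethyl-2,3-dihydro-1H-inden-4-yl)methyl acetate
Product: 17 [6-{[(tert-butyldimethylsilyl)oxy]methyl}-5-(2-hydroxyethyl)-2,2-dimethyl-2,3-dihydro-1H-inden-4-yl]methyl acetate, via B-alkyl-9-BBN adduct 16 (not isolated)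
Conditions: 9-BBN (0.5 M in THF, 1.5 equiv), 0 °C → rt, 12 h; then 30 % H2O2, 3 M aq. NaOAc, 0 °C → rt
Reagents that add atoms: 9-borabicyclo[3.3.1]nonane B1C2CCCC1CCC2 (its atoms are in 16 only); hydrogen peroxide OO
Why: Anti-Markovnikov hydroboration with bulky 9-BBN puts boron on the terminal carbon, and acetate-buffered peroxide oxidation spares the acetate and the silyl ether.

**Step 12**
Reactants: 17 [6-{[(tert-butyldimethylsilyl)oxy]methyl}-5-(2-hydroxyethyl)-2,2-dimethyl-2,3-dihydro-1H-inden-4-yl]methyl acetate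
Product: 18 [6-{[(tert-butyldimethylsilyl)oxy]methyl}-5-(2-chloroethyl)-2,2-dimethyl-2,3-dihydro-1H-inden-4-yl]methyl acetate
Conditions: PPh3 (1.5 equiv) and NCS (1.5 equiv) premixed, CH2Cl2, 0 °C; then 17, 0 °C → rt
Reagents that add atoms: N-chlorosuccinimide O=C1CCC(=O)N1Cl
Why: Appel-type chlorination: chloride displaces the alkoxyphosphonium at a primary carbon by SN2 under neutral conditions that leave acetate and TBS ether alone.

**Step 13**
Reactants: 18 [6-{[(tert-butyldimethylsilyl)oxy]methyl}-5-(2-chloroethyl)-2,2-dimethyl-2,3-dihydro-1H-inden-4-yl]methyl acetate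
Product: 19 [5-(2-chloroethyl)-6-(hydroxymethyl)-2,2-dimethyl-2,3-dihydro-1H-inden-4-yl]methyl acetate
Conditions: HF·pyridine, THF/pyridine, 0 °C → rt
Reagents that add atoms: none
Why: Acidic fluoride desilylation; HF·pyridine is used instead of TBAF because a free alkoxide could close onto the CH2CH2Cl arm (isochroman) or cleave the acetate.

**Step 14**
Reactants: 19 [5-(2-chloroethyl)-6-(hydroxymethyl)-2,2-dimethyl-2,3-dihydro-1H-inden-4-yl]methyl acetate
Product: 20 [4-(acetoxymethyl)-5-(2-chloroethyl)-2,2-dimethyl-2,3-dihydro-1H-inden-6-yl]methyl butanoate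
Conditions: (n-PrCO)2O (1.5 equiv), pyridine, DMAP (5 mol %), CH2Cl2, 0 °C
Reagents that add atoms: butanoic anhydride CCCC(=O)OC(=O)CCC
Why: DMAP-catalysed esterification of the primary benzylic alcohol is fast at 0 °C and leaves the chloride and acetate untouched, giving the target.

**Compound list**
1 | 3-methylcyclopent-2-en-1-one | CC1=CC(=O)CC1 | starting material
2 | 3,3-dimethylcyclopentan-1-one | CC1(C)CCC(=O)C1 | intermediate
3 | ethyl formate | CCOC=O | starting material
4 | (2Z)-2-(hydroxymethylidene)-4,4-dimethylcyclopentan-1-one (enol form of 4,4-dimethyl-2-oxocyclopentane-1-carbaldehyde) | O=C1CC(C)(C)C/C1=C/O | intermediate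
5 | dimethyl 3-oxopentanedioate (dimethyl acetonedicarboxylate) | COC(=O)CC(=O)CC(=O)OC | starting material
6 | dimethyl 2-[(4,4-dimethyl-2-oxocyclopentyl)methylidene]-3-oxopentanedioate (Knoevenagel adduct, E/Z not fixed) | COC(=O)CC(=O)C(=CC1CC(C)(C)CC1=O)C(=O)OC | intermediate (not isolated)
7 | dimethyl 5-hydroxy-2,2-dimethyl-2,3-dihydro-1H-indene-4,6-dicarboxylate | COC(=O)c1cc2c(c(C(=O)OC)c1O)CC(C)(C)C2 | intermediate
8 | dimethyl 2,2-dimethyl-5-[(trifluoromethanesulfonyl)oxy]-2,3-dihydro-1H-indene-4,6-dicarboxylate | COC(=O)c1cc2c(c(C(=O)OC)c1OS(=O)(=O)C(F)(F)F)CC(C)(C)C2 | intermediate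
9 | dimethyl 5-ethenyl-2,2-dimethyl-2,3-dihydro-1H-indene-4,6-dicarboxylate | COC(=O)c1cc2c(c(C(=O)OC)c1C=C)CC(C)(C)C2 | intermediate
10 | 5-ethenyl-4-(methoxycarbonyl)-2,2-dimethyl-2,3-dihydro-1H-indene-6-carboxylic acid | OC(=O)c1cc2c(c(C(=O)OC)c1C=C)CC(C)(C)C2 | intermediate
11 | mixed isobutyl carbonic anhydride of 10 | CC(C)COC(=O)OC(=O)c1cc2c(c(C(=O)OC)c1C=C)CC(C)(C)C2 | intermediate (not isolated)
12 | methyl 5-ethenyl-6-(hydroxymethyl)-2,2-dimethyl-2,3-dihydro-1H-indene-4-carboxylate | OCc1cc2c(c(C(=O)OC)c1C=C)CC(C)(C)C2 | intermediate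
13 | methyl 6-{[(tert-butyldimethylsilyl)oxy]methyl}-5-ethenyl-2,2-dimethyl-2,3-dihydro-1H-indene-4-carboxylate | CC(C)(C)[Si](C)(C)OCc1cc2c(c(C(=O)OC)c1C=C)CC(C)(C)C2 | intermediate
14 | (6-{[(tert-butyldimethylsilyl)oxy]methyl}-5-ethenyl-2,2-dimethyl-2,3-dihydro-1H-inden-4-yl)methanol | CC(C)(C)[Si](C)(C)OCc1cc2c(c(CO)c1C=C)CC(C)(C)C2 | intermediate
15 | (6-{[(tert-butyldimethylsilyl)oxy]methyl}-5-ethenyl-2,2-dimethyl-2,3-dihydro-1H-inden-4-yl)methyl acetate | CC(C)(C)[Si](C)(C)OCc1cc2c(c(COC(C)=O)c1C=C)CC(C)(C)C2 | intermediate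
16 | 9-{2-[4-(acetoxymethyl)-6-{[(tert-butyldimethylsilyl)oxy]methyl}-2,2-dimethyl-2,3-dihydro-1H-inden-5-yl]ethyl}-9-borabicyclo[3.3.1]nonane | CC(C)(C)[Si](C)(C)OCc1cc2c(c(COC(C)=O)c1CCB1C3CCCC1CCC3)CC(C)(C)C2 | intermediate (not isolated)
17 | [6-{[(tert-butyldimethylsilyl)oxy]methyl}-5-(2-hydroxyethyl)-2,2-dimethyl-2,3-dihydro-1H-inden-4-yl]methyl acetate | CC(C)(C)[Si](C)(C)OCc1cc2c(c(COC(C)=O)c1CCO)CC(C)(C)C2 | intermediate
18 | [6-{[(tert-butyldimethylsilyl)oxy]methyl}-5-(2-chloroethyl)-2,2-dimethyl-2,3-dihydro-1H-inden-4-yl]methyl acetate | CC(C)(C)[Si](C)(C)OCc1cc2c(c(COC(C)=O)c1CCCl)CC(C)(C)C2 | intermediate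
19 | [5-(2-chloroethyl)-6-(hydroxymethyl)-2,2-dimethyl-2,3-dihydro-1H-inden-4-yl]methyl acetate | OCc1cc2c(c(COC(C)=O)c1CCCl)CC(C)(C)C2 | intermediate
20 | [4-(acetoxymethyl)-5-(2-chloroethyl)-2,2-dimethyl-2,3-dihydro-1H-inden-6-yl]methyl butanoate (CNP0321917.0, achiral) | CCCC(=O)OCc1cc2c(c(COC(C)=O)c1CCCl)CC(C)(C)C2 | target

**Totals.** 14 steps; the longest linear sequence is 14 steps (fully linear from 1).

**Three steps most likely to fail, with fallbacks**

Step 3 (benzannulation; risk of retro-Claisen deformylation of 4 or self-condensation of 5 under methoxide). The fallback sets out from 2. Heating 2 with N,N-dimethylformamide dimethyl acetal (neat, 100 °C) gives the enaminone (2E)-2-[(dimethylamino)methylidene]-4,4-dimethylcyclopentan-1-one F1, a 1,3-dielectrophile that cannot deformylate. Condensing F1 with 5 in AcOH/toluene at reflux (addition–elimination of dimethylamine, then aldol closure and dehydration) gives the phenol, and the route is rejoined at 7.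

Step 5 (Stille coupling at a doubly ortho-substituted triflate). The fallback sets out from 8. Sonogashira coupling with ethynyltrimethylsilane (PdCl2(PPh3)2, CuI, Et3N, DMF, 70 °C) gives dimethyl 2,2-dimethyl-5-[(trimethylsilyl)ethynyl]-2,3-dihydro-1H-indene-4,6-dicarboxylate F2; the rod-shaped alkyne is less sensitive to the flanking esters. Catalytic K2CO3 in MeOH removes the silyl group to give dimethyl 5-ethynyl-2,2-dimethyl-2,3-dihydro-1H-indene-4,6-dicarboxylate F3. Lindlar semihydrogenation (H2, Pd/CaCO3–Pb, quinoline, EtOAc) returns to the route at 9.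

Step 6 (regioselective mono-saponification; risk of diacid or the wrong half-ester). The fallback sets out from 9. LiAlH4 (THF, 0 °C → rt) reduces both esters to the diol (5-ethenyl-2,2-dimethyl-2,3-dihydro-1H-indene-4,6-diyl)dimethanol F4. The two hydroxyls are then distinguished by size-selective silylation (1.0 equiv TBSCl, imidazole, CH2Cl2, −20 °C), which takes the C6 CH2OH that has only one ortho neighbour. This comes back to the route at 14, bypassing steps 6–9.

**Further compounds**
F1 | step 3 | (2E)-2-[(dimethylamino)methylidene]-4,4-dimethylcyclopentan-1-one | O=C1CC(C)(C)C/C1=C\N(C)C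
F2 | step 5 | dimethyl 2,2-dimethyl-5-[(trimethylsilyl)ethynyl]-2,3-dihydro-1H-indene-4,6-dicarboxylate | COC(=O)c1cc2c(c(C(=O)OC)c1C#C[Si](C)(C)C)CC(C)(C)C2
F3 | step 5 | dimethyl 5-ethynyl-2,2-dimethyl-2,3-dihydro-1H-indene-4,6-dicarboxylate | COC(=O)c1cc2c(c(C(=O)OC)c1C#C)CC(C)(C)C2
F4 | step 6 | (5-ethenyl-2,2-dimethyl-2,3-dihydro-1H-indene-4,6-diyl)dimethanol | OCc1cc2c(c(CO)c1C=C)CC(C)(C)C2
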